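The violet run is this very flask, followed to 80.0 s, so I read the pace from it and the balance from the charges.

- violet: substrate 1 mM; reagent 0.90 mM; scavenger 0.30 mM; free catalyst 25 µM; the very flask that is asked about, followed so far
- flask: substrate 1.0 mM; reagent 0.900 mM; scavenger 0.300 mM; free catalyst 25 µM; time 2.5 min

violet run (percent of the substrate charged)

| time / s | substrate / % | target / % |
|---|---|---|
| 12.0 | 87 | 14 |
| 25.0 | 70 | 30 |
| 40.0 | 58 | 44 |
| 50.0 | 49 | 48 |
| 60.0 | 45 | 59 |
| 80.0 | 38 | 62 |

(standard deviation of a reading: 1.5 percentage points)

- the earlier runs do not show how much of reagent is bound; that part of a forecast is a guess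

- part of the substrate that has reacted at 2.5 min
- share of the unused reagent that is free and not bound as idle adduct, at 2.5 min

Reagent is the limiting reagent, at 0.900 mM against 1.0 mM of substrate. I suppose each turnover uses one reagent and frees one released group, which scavenger removes or reagent holds as idle adduct. Unused reagent, [reagent] + [idle adduct], is then the reagent charge less the substrate turned over, to within the catalyst charge of 25 µM. The surplus of released group, once scavenger is spent, is the substrate turned over less the scavenger charge. The two are equal at the crossover conversion, the mean of the reagent and scavenger charges divided by the substrate charge: 60.0 %.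

In the first instants substrate falls to 87 % by 12.0 s. In the middle, from 25.0 s to 60.0 s, substrate loses 25 percentage points, and target reads 59 % against the crossover of 60.0 %. Then substrate loses 7 points by 80.0 s, where target reads 62 %. If scavenger is spent by then, the count on that reading gives a surplus of 0.320 mM against 0.280 mM of unused reagent. Each further turnover widens that gap. If binding is tight, my free share at 2.5 min is near zero, but the tightness is my guess. I place conversion above that last reading and below the reagent's ceiling of 90.0 %.

The forecast gives 72 % (66 % to 79 %) and a free share of 60 % (30 % to 90 %), adding “this is largely a guess”.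

The flask gives 74.7 % reacted and a free share of 6.84 %.

    reagent + free catalyst → catalyst intermediate A (k = 4100 M⁻¹ s⁻¹)
    catalyst intermediate A → released group + catalyst intermediate B (k = 4.10 s⁻¹)
    substrate + catalyst intermediate B ⇌ catalyst intermediate C (K = 4000 M⁻¹, k = 1900 M⁻¹ s⁻¹)
    catalyst intermediate C → free catalyst + target (k = 1.60 s⁻¹)
    reagent + released group ⇌ idle adduct, settled at all times (K = 44000 M⁻¹)
    scavenger + released group → scavenged by-product (k = 2000 M⁻¹ s⁻¹)

This flask ends past the crossover of 60.0 %. The count gives 0.153 mM of unused reagent against a surplus of 0.447 mM, and idle adduct stands at 0.140 mM. A neighbouring flask, charged with 0.0062 mM of free catalyst, has the same crossover, but its conversion reaches 42.0 %. Its unused reagent is 0.480 mM, of which 0.167 mM is idle adduct, and its free share is 64.9 %.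

Readings and results are simulated from invented constants, noise included.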